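**Strategy.** The ten-membered ring is disconnected at C2–C3 (germacrane numbering), which lies between the C4=C5 alkene and the oxygenated C1/C10 pair: a retro-oxy-Cope relationship. The key step is an anionic oxy-Cope ring expansion of a cis-1-vinyl-2-isopropenylcyclohexanol (ring carbons C5–C10). In one operation it forms C2–C3, closes the cyclodecadiene, sets the (Z)-C4=C5 alkene and delivers the C1(10) enolate, which is hydroxylated at C1 in the same flask. The precursor is a compact tricycle in which the butenolide is carried as a base-stable 2,5-dihydrofuran and the C8/C13 oxygens as an acetonide; its four stereocentres derive from one asymmetric epoxidation of a quinone monoketal.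

Key step: step 11

Remark: positions in all intermediates are given in germacrane numbering (ring carbons C1–C10, C11, lactone carbon C12, acetoxymethyl carbon C13, exocyclic methylene C14, methyl C15).
Remark: the sense of induction of the tartrate-mediated epoxidation is assumed to be the one drawn for diisopropyl L-tartrate; if it is the opposite, the D-ester is used.

**Step 1**
Reactants: 1 4,4-dimethoxycyclohexa-2,5-dien-1-one
Product: 2 (1R,6S)-5,5-dimethoxy-7-oxabicyclo[4.1.0]hept-3-en-2-one
Conditions: Ph3COOH (1.0 equiv), NaN(SiMe3)2, diisopropyl L-tartrate, PhMe, −65 °C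
Reagents that add atoms: trityl hydroperoxide, OOC(c1ccccc1)(c1ccccc1)c1ccccc1
Why: Tartrate-mediated nucleophilic (Weitz–Scheffer-type) epoxidation of one of the two homotopic enone double bonds of the achiral dienone sets both epoxide carbons (C8, C9) under reagent control, and one equivalent of oxidant at low temperature limits bis-epoxidation.

**Step 2**
Reactants: 2 (1R,6S)-5,5-dimethoxy-7-oxabicyclo[4.1.0]hept-3-en-2-one; 3 vinylmagnesium bromide
Product: 4 (1R,2S,6S)-2-ethenyl-5,5-dimethoxy-7-oxabicyclo[4.1.0]hept-3-en-2-ol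
Conditions: CH2=CHMgBr, THF, −78 °C; aq. NH4Cl
Reagents that add atoms: none
Why: 1,2-Grignard addition to the carbonyl of an α,β-epoxy enone should occur on the face opposite the epoxide oxygen, which sets C10 with the hydroxyl cis to the epoxide and the vinyl group trans to it.

**Step 3**
Reactants: 4 (1R,2S,6S)-2-ethenyl-5,5-dimethoxy-7-oxabicyclo[4.1.0]hept-3-en-2-ol
Product: 5 (1S,5S)-1-ethenyl-4,4-dimethoxycyclohex-2-ene-1,5-diol
Conditions: LiAlH4, THF, 0 °C → rt
Reagents that add atoms: none
Why: Hydride SN2 opening of the epoxide (LiAlH4 reduction) should occur at C9, because the carbon next to the ketal is deactivated inductively and sterically; the C8–O bond is untouched, so the cis-1,3-diol keeps the C8 configuration.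

**Step 4**
Reactants: 5 (1S,5S)-1-ethenyl-4,4-dimethoxycyclohex-2-ene-1,5-diol
Product: 6 (1S,2S,4S,6R)-2-ethenyl-5,5-dimethoxy-7-oxabicyclo[4.1.0]heptane-2,4-diol
Conditions: VO(acac)2 (5 mol %), t-BuOOH, CH2Cl2, 0 °C
Reagents that add atoms: tert-butyl hydroperoxide, CC(C)(C)OO
Why: Vanadium-catalysed hydroxyl-directed epoxidation: the ring alkene is allylic to the tertiary and homoallylic to the secondary hydroxyl, both on the same face, so oxygen is delivered syn to them (C5 and C6 set), while the monosubstituted vinyl group reacts far more slowly.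

**Step 5**
Reactants: 6 (1S,2S,4S,6R)-2-ethenyl-5,5-dimethoxy-7-oxabicyclo[4.1.0]heptane-2,4-diol; 7 isopropenylmagnesium bromide
Product: 8 (1S,2R,3R,5S)-1-ethenyl-4,4-dimethoxy-2-(prop-1-en-2-yl)cyclohexane-1,3,5-triol
Conditions: CH2=C(CH3)MgBr (3.5 equiv), CuI (15 mol %), THF, −30 → 0 °C
Reagents that add atoms: none
Why: Copper-catalysed Grignard opening of the epoxide (SN2, inversion): the magnesium cis-1,3-dialkoxide holds both oxygens axial and the ketal deactivates the neighbouring carbon, so trans-diaxial attack should occur at C5, placing isopropenyl trans to the new C6 hydroxyl and cis to the vinyl group.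

**Step 6**
Reactants: 8 (1S,2R,3R,5S)-1-ethenyl-4,4-dimethoxy-2-(prop-1-en-2-yl)cyclohexane-1,3,5-triol
Product: 9 C8 mono-pivalate of 8 (ester on the secondary hydroxyl next to the ring CH2; stereocentres as in 8)
Conditions: PivCl (1.1 equiv), pyridine, DMAP (cat.), CH2Cl2, 0 °C
Reagents that add atoms: pivaloyl chloride, CC(C)(C)C(=O)Cl
Why: Site-selective acylation: the bulky acid chloride should esterify the less hindered secondary hydroxyl (C8, next to a CH2) in preference to the C6 hydroxyl (next to the isopropenyl-bearing carbon) and the tertiary one; no stereocentre is touched.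

**Step 7**
Reactants: 9 C8 mono-pivalate of 8
Product: 10 C7 ketone: 2-hydroxy-6-(pivaloyloxy)cyclohexan-1-one with 3-(prop-1-en-2-yl), 4-ethenyl and 4-hydroxy groups (C6–OH, C8–OPiv and C10–OH on one face; isopropenyl and vinyl on the other)
Conditions: PPTS, acetone/H2O (10:1), 45 °C
Reagents that add atoms: water, O
Why: Acid-catalysed hydrolysis of the dimethyl ketal under buffered conditions that should spare the tertiary allylic alcohol and the pivalate; C6 and C8, now α to the ketone, already carry their oxygens in the thermodynamically preferred equatorial positions.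

**Step 8**
Reactants: 10 C7 ketone; 11 ethyl 2-(diethoxyphosphoryl)prop-2-enoate
Product: 12 ethyl 6-ethenyl-6-hydroxy-4-(pivaloyloxy)-7-(prop-1-en-2-yl)-2,4,5,6,7,7a-hexahydro-1-benzofuran-3-carboxylate (ring O at C7a, 4-O and 6-OH on one face; 7-isopropenyl and 6-vinyl on the other)
Conditions: Cs2CO3 (1.1 equiv), MeCN, 0 °C → rt
Reagents that add atoms: none
Why: Tandem oxa-Michael/intramolecular Horner–Wadsworth–Emmons annulation: the C6 alkoxide adds to the phosphonoacrylate and the phosphonate carbanion olefinates the adjacent C7 ketone in a five-membered mode, giving the 2,5-dihydrofuran-3-carboxylate (C7=C11) without touching C6 or C8; the tertiary hydroxyl is too hindered to compete.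

**Step 9**
Reactants: 12 dihydrofuran ester
Product: 13 6-ethenyl-3-(hydroxymethyl)-7-(prop-1-en-2-yl)-2,4,5,6,7,7a-hexahydro-1-benzofuran-4,6-diol (configuration as in 12)
Conditions: i-Bu2AlH (6 equiv), CH2Cl2, −78 → 0 °C; Rochelle salt
Reagents that add atoms: none
Why: 1,2-Reduction of the conjugated ester to the primary allylic alcohol (C13–OH) with i-Bu2AlH, which cleaves the pivalate in the same operation; no stereocentre changes.

**Step 10**
Reactants: 13 triol
Product: 14 8,13-O-isopropylidene derivative of 13 (seven-membered 1,3-dioxepine fused to the dihydrofuran and cyclohexane rings; tertiary C10–OH free)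
Conditions: 2,2-dimethoxypropane, PPTS (cat.), CH2Cl2, 0 °C → rt
Reagents that add atoms: 2,2-dimethoxypropane, COC(C)(C)OC
Why: Acetonide formation (acetal exchange) across the (Z)-ene-1,4-diol; a bridge to the tertiary C10 hydroxyl would need a strained 1,3-diaxial bicycle, so that hydroxyl should stay free for the key step.

**Step 11**
Reactants: 14 tricyclic carbinol
Product: 17 (1S,6R,8S)-1-[(tert-butyldimethylsilyl)oxy]-6,12-epoxy-8,13-(isopropylidenedioxy)-14-norgermacra-4Z,7(11)-dien-10-one, via potassium enolate 15 (not isolated), via potassium alkoxide 16 (not isolated)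
Conditions: KH, 18-crown-6, THF, 0 °C → rt; then 2-(phenylsulfonyl)-3-phenyloxaziridine, −78 °C; then TBSOTf, −78 → 0 °C
Reagents that add atoms: 2-(phenylsulfonyl)-3-phenyloxaziridine, O=S(=O)(N1OC1c1ccccc1)c1ccccc1; tert-butyldimethylsilyl trifluoromethanesulfonate, CC(C)(C)[Si](C)(C)OS(=O)(=O)C(F)(F)F
Why: Deprotonation of the tertiary alcohol gives the potassium alkoxide, whose anionic oxy-Cope [3,3] shift breaks C5–C10 and forms C2–C3, expanding the cyclohexane to the cyclodecadienone enolate 15; the closest known reaction type is the anionic oxy-Cope ring expansion of 1,2-dialkenylcyclohexanols with trapping of the regiodefined enolate. The ten-membered ring is closed by this concerted, suprafacial sigmatropic bond formation through a chair-like six-centre transition state, not by a polar cyclization. Because vinyl and isopropenyl are cis and the ground-state chair has every other substituent equatorial with the vinyl axial, C6 sits pseudo-axial on C5 in that transition state and the C4=C5 alkene should form with Z geometry. The E-enolate is formed with its inner face covered by the C4=C5 unit across the ring, so the oxaziridine should transfer oxygen to the outer face of C1 and set 1S (alkoxide 16) before silylation to 17. The step needs a regiodefined C1(10) enolate, since proton shift to C9 would expel the C8 oxygen; the absence of a proton source, low temperature and immediate oxidation secure this. The dihydrofuran and the acetonide carry no acidic hydrogen, so they are inert to the potassium alkoxide.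

**Step 12**
Reactants: 17 silyloxy ketone
Product: 18 (1S,6R,8S)-1-[(tert-butyldimethylsilyl)oxy]-6,12-epoxy-8,13-(isopropylidenedioxy)germacra-4Z,7(11),10(14)-triene
Conditions: Zn, CH2Br2, TiCl4, THF/CH2Cl2, 0 °C → rt
Reagents that add atoms: dibromomethane, BrCBr
Why: Takai–Lombardo methylenation: the non-basic zinc/titanium methylene reagent should convert the C10 ketone into the exocyclic methylene without epimerizing C1 or eliminating the β-oxygen at C8, as a basic Wittig ylide might.

**Step 13**
Reactants: 18 triene acetonide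
Product: 19 (1S,6R,8S)-1-[(tert-butyldimethylsilyl)oxy]-6,12-epoxygermacra-4Z,7(11),10(14)-triene-8,13-diol
Conditions: PPTS, MeOH, 0 °C → rt
Reagents that add atoms: none
Why: Mild acid-catalysed methanolysis of the seven-membered acetonide should free the C8 and C13 hydroxyls while the secondary TBS ether and the ring ether survive.

**Step 14**
Reactants: 19 diol
Product: 20 (1S,6R,8S)-1-[(tert-butyldimethylsilyl)oxy]-6,12-epoxygermacra-4Z,7(11),10(14)-triene-8,13-diyl diacetate
Conditions: Ac2O, pyridine, DMAP (cat.), CH2Cl2, 0 °C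
Reagents that add atoms: acetic anhydride, CC(=O)OC(C)=O
Why: DMAP-catalysed acetylation of the secondary and the primary hydroxyl; C1 is silylated and stays untouched.

**Step 15**
Reactants: 20 diacetate
Product: 21 1-O-(tert-butyldimethylsilyl) ether of the target
Conditions: CrO3, 3,5-dimethylpyrazole, CH2Cl2, −20 °C
Reagents that add atoms: chromium trioxide, O=[Cr](=O)=O
Why: Allylic oxidation with hexavalent chromium (CrO3–3,5-dimethylpyrazole), the known conversion of 2,5-dihydrofurans into butenolides: C12 is the only unhindered methylene that is both allylic and α to an ether oxygen, C6–H is tertiary and lies in the plane of the adjacent Z-alkene, and the C8/C13 C–H bonds are deactivated by acetoxy groups.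

**Step 16**
Reactants: 21 silyl ether
Product: 22 8α,13-diacetoxy-1α-hydroxygermacra-4,7(11),10(14)-trien-6α,12-olide
Conditions: HF·pyridine, pyridine, THF, 0 °C → rt
Reagents that add atoms: none
Why: Buffered fluoride desilylation cleaves the Si–O bond at C1 with retention and should leave the acetates and the butenolide intact.

**Compound list**
1 | 4,4-dimethoxycyclohexa-2,5-dien-1-one | COC1(OC)C=CC(=O)C=C1 | starting material
2 | (1R,6S)-5,5-dimethoxy-7-oxabicyclo[4.1.0]hept-3-en-2-one | O=C1C=CC(OC)(OC)[C@H]2O[C@@H]12 | intermediate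
3 | vinylmagnesium bromide | C=C[Mg]Br | starting material
4 | (1R,2S,6S)-2-ethenyl-5,5-dimethoxy-7-oxabicyclo[4.1.0]hept-3-en-2-ol | C=C[C@]1(O)C=CC(OC)(OC)[C@H]2O[C@@H]12 | intermediate
5 | (1S,5S)-1-ethenyl-4,4-dimethoxycyclohex-2-ene-1,5-diol | C=C[C@]1(O)C=CC(OC)(OC)[C@@H](O)C1 | intermediate
6 | (1S,2S,4S,6R)-2-ethenyl-5,5-dimethoxy-7-oxabicyclo[4.1.0]heptane-2,4-diol | C=C[C@]1(O)[C@H]2O[C@H]2C(OC)(OC)[C@@H](O)C1 | intermediate
7 | isopropenylmagnesium bromide | CC(=C)[Mg]Br | starting material
8 | (1S,2R,3R,5S)-1-ethenyl-4,4-dimethoxy-2-(prop-1-en-2-yl)cyclohexane-1,3,5-triol | C=C[C@]1(O)[C@H](C(C)=C)[C@@H](O)C(OC)(OC)[C@@H](O)C1 | intermediate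
9 | C8 mono-pivalate of 8 | C=C[C@]1(O)[C@H](C(C)=C)[C@@H](O)C(OC)(OC)[C@@H](OC(=O)C(C)(C)C)C1 | intermediate
10 | C7 ketone (2-hydroxy-6-pivaloyloxy cyclohexanone with 3-isopropenyl, 4-ethenyl, 4-hydroxy) | C=C[C@]1(O)[C@H](C(C)=C)[C@@H](O)C(=O)[C@@H](OC(=O)C(C)(C)C)C1 | intermediate
11 | ethyl 2-(diethoxyphosphoryl)prop-2-enoate | CCOC(=O)C(=C)P(=O)(OCC)OCC | starting material
12 | ethyl 6-ethenyl-6-hydroxy-4-(pivaloyloxy)-7-(prop-1-en-2-yl)-2,4,5,6,7,7a-hexahydro-1-benzofuran-3-carboxylate | C=C[C@]1(O)[C@H](C(C)=C)[C@H]2OCC(C(=O)OCC)=C2[C@@H](OC(=O)C(C)(C)C)C1 | intermediate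
13 | 6-ethenyl-3-(hydroxymethyl)-7-(prop-1-en-2-yl)-2,4,5,6,7,7a-hexahydro-1-benzofuran-4,6-diol | C=C[C@]1(O)[C@H](C(C)=C)[C@H]2OCC(CO)=C2[C@@H](O)C1 | intermediate
14 | 8,13-O-isopropylidene derivative of 13 (tertiary C10–OH free) | C=C[C@]1(O)[C@H](C(C)=C)[C@H]2OCC3=C2[C@H](C1)OC(C)(C)OC3 | intermediate
15 | potassium (1(10)Z,4Z)-enolate of the ring-expanded C10 ketone | [K+].[O-]/C1=C\CC/C(C)=C\[C@H]2OCC3=C2[C@H](C1)OC(C)(C)OC3 | intermediate
16 | potassium alkoxide of the (1S)-1-hydroxy-10-ketone | O=C1C[C@@H]2OC(C)(C)OCC3=C2[C@H](OC3)/C=C(/C)CC[C@@H]1[O-].[K+] | intermediate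
17 | (1S,6R,8S)-1-[(tert-butyldimethylsilyl)oxy]-6,12-epoxy-8,13-(isopropylidenedioxy)-14-norgermacra-4Z,7(11)-dien-10-one | O=C1C[C@@H]2OC(C)(C)OCC3=C2[C@H](OC3)/C=C(/C)CC[C@@H]1O[Si](C)(C)C(C)(C)C | intermediate
18 | (1S,6R,8S)-1-[(tert-butyldimethylsilyl)oxy]-6,12-epoxy-8,13-(isopropylidenedioxy)germacra-4Z,7(11),10(14)-triene | C=C1C[C@@H]2OC(C)(C)OCC3=C2[C@H](OC3)/C=C(/C)CC[C@@H]1O[Si](C)(C)C(C)(C)C | intermediate
19 | (1S,6R,8S)-1-[(tert-butyldimethylsilyl)oxy]-6,12-epoxygermacra-4Z,7(11),10(14)-triene-8,13-diol | C=C1C[C@H](O)C2=C(CO)CO[C@@H]2/C=C(/C)CC[C@@H]1O[Si](C)(C)C(C)(C)C | intermediate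
20 | 8,13-diacetate of 19 | C=C1C[C@H](OC(C)=O)C2=C(COC(C)=O)CO[C@@H]2/C=C(/C)CC[C@@H]1O[Si](C)(C)C(C)(C)C | intermediate
21 | 1-O-(tert-butyldimethylsilyl) ether of the target | C=C1C[C@H](OC(C)=O)C2=C(COC(C)=O)C(=O)O[C@@H]2/C=C(/C)CC[C@@H]1O[Si](C)(C)C(C)(C)C | intermediate
22 | 8α,13-diacetoxy-1α-hydroxygermacra-4,7(11),10(14)-trien-6α,12-olide (1S,4Z,6R,8S) | C=C1C[C@H](OC(C)=O)C2=C(COC(C)=O)C(=O)O[C@@H]2/C=C(/C)CC[C@@H]1O | target

**Total step count:** 16
**Longest linear sequence:** 16 steps (from 1)

**Steps most likely to fail**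

1. Step 11. The kinetically formed enolate may equilibrate toward C9 and expel the C8 oxygen, the oxygen transfer may lose face selectivity, or the hindered alkoxide may silylate incompletely. The fallback sets out from 14 and comes back at 17, and separates ring expansion from oxygenation. The KH/18-crown-6 rearrangement is quenched at −78 °C with TMSCl/Et3N to isolate the trimethylsilyl enol ether F1. Rubottom oxidation of F1 with dimethyldioxirane in acetone at −78 °C, followed by brief citric acid/MeOH treatment, gives the free α-hydroxy ketone F2. TBSOTf/2,6-lutidine then gives 17.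

2. Step 5. The nucleophile may attack the other epoxide carbon, or the magnesium halide may trigger a semipinacol shift of the neighbouring carbinol. The fallback sets out from 5 and comes back at 10, and replaces the epoxide opening by a conjugate addition. PivCl/pyridine acylates the secondary hydroxyl to give the diol mono-pivalate F3. PPTS in aqueous acetone hydrolyses the allylic ketal to the 4-hydroxy-4-vinylcyclohexenone F4. CH2=C(CH3)MgBr with CuBr·SMe2 and TMSCl at −78 °C adds isopropenyl to C5 anti to the C10 oxygen and gives the bis(trimethylsilyl) compound F5 (enol ether and tertiary silyl ether). Rubottom oxidation of F5 with dimethyldioxirane, anti to the new isopropenyl group, then citric acid/MeOH gives 10.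

3. Step 15. Hydrogen abstraction may occur at other allylic C–H bonds of the flexible triene (C6–H, C3–H2, C1–H), or the dihydrofuran may aromatize to the furan. The fallback sets out from 13 and comes back at 22. It moves the ether oxidation to the rigid bicycle and makes the ring expansion neutral. Ac2O/pyridine gives the 8,13-diacetate F6, and TMS-imidazole gives its tertiary trimethylsilyl ether F7. CrO3–3,5-dimethylpyrazole, now facing a single ether methylene, gives the butenolide F8. Thermal siloxy-Cope rearrangement of F8 (o-dichlorobenzene, 200 °C, sealed tube) gives the ten-membered trimethylsilyl enol ether F9. Rubottom oxidation with dimethyldioxirane and mild acid work-up gives the α-hydroxy ketone F10. Zn/CH2Br2/TiCl4 methylenation, which tolerates the lactone and the acetates, gives 22.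

**Further compounds**
F1 | step 11 | trimethylsilyl enol ether of the ring-expanded ketone (1(10)Z,4Z) | C[Si](C)(C)O/C1=C\CC/C(C)=C\[C@H]2OCC3=C2[C@H](C1)OC(C)(C)OC3
F2 | step 11 | (1S)-1-hydroxy-10-ketone (17 without the silyl group) | O=C1C[C@@H]2OC(C)(C)OCC3=C2[C@H](OC3)/C=C(/C)CC[C@@H]1O
F3 | step 5 | C8 mono-pivalate of diol 5 | C=C[C@]1(O)C=CC(OC)(OC)[C@@H](OC(=O)C(C)(C)C)C1
F4 | step 5 | 4-ethenyl-4-hydroxy-6-(pivaloyloxy)cyclohex-2-en-1-one | C=C[C@]1(O)C=CC(=O)[C@@H](OC(=O)C(C)(C)C)C1
F5 | step 5 | conjugate adduct as trimethylsilyl enol ether and tertiary trimethylsilyl ether | C=C[C@]1(O[Si](C)(C)C)[C@H](C(C)=C)C=C(O[Si](C)(C)C)[C@@H](OC(=O)C(C)(C)C)C1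
F6 | step 15 | 8,13-diacetate of triol 13 | C=C[C@]1(O)[C@H](C(C)=C)[C@H]2OCC(COC(C)=O)=C2[C@@H](OC(C)=O)C1
F7 | step 15 | tertiary trimethylsilyl ether of F6 | C=C[C@]1(O[Si](C)(C)C)[C@H](C(C)=C)[C@H]2OCC(COC(C)=O)=C2[C@@H](OC(C)=O)C1
F8 | step 15 | bicyclic butenolide (C12 lactone) from F7 | C=C[C@]1(O[Si](C)(C)C)[C@H](C(C)=C)[C@H]2OC(=O)C(COC(C)=O)=C2[C@@H](OC(C)=O)C1
F9 | step 15 | ten-membered trimethylsilyl enol ether with butenolide and both acetates | C[Si](C)(C)O/C1=C\CC/C(C)=C\[C@H]2OC(=O)C(COC(C)=O)=C2[C@@H](OC(C)=O)C1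
F10 | step 15 | 8α,13-diacetoxy-1α-hydroxy-10-oxo-14-norgermacra-4Z,7(11)-dien-6α,12-olide | O=C1C[C@H](OC(C)=O)C2=C(COC(C)=O)C(=O)O[C@@H]2/C=C(/C)CC[C@@H]1O
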